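**Assumption:** the target SMILES has no stereocenters, so it is achiral and no enantioselective step is needed. The transient benzhydrol stereocenters in 11, 16, 17 and 18 are racemic and are destroyed by oxidation (steps 10 and 17).

## Retrosynthetic overview
1. Target **21** ⇐ bis-MOM ketone **20** (acid deprotection). The late coupling is the C(=O)–CH2 bond, made by a Weinreb ketone synthesis: benzylic Grignard from chloride **13** + Weinreb amide **19**.
2. Ring-A fragment **13** ⇐ hydroxymethyl benzophenone **12** ⇐ diol **11** ⇐ ArLi + hydroxymethyl-aldehyde **10** ⇐ Comins ortho-lithiation of aldehyde **9** ⇐ **8** ⇐ phenol **7**.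
3. Ring-B fragment **19** ⇐ benzhydrol **16** via phthalide **17** (which masks both the acid and the carbinol), with **16** from aryl bromide **15** + aldehyde **3**.
4. Both arene cores come from 4-methoxy-3-methylphenol **7** (o-cresol → methyl ether → Friedel–Crafts acylation → Baeyer–Villiger). The 2,6-dimethoxyphenyl units come from resorcinol via **2** and **3**.
5. No carbocycle is constructed. The only ring formed and then opened is the transient lactone **17**.

## Route

**Step 1**
Reactants: 1 (resorcinol)
Product: 2 (1,3-dimethoxybenzene)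
Conditions: MeI, K2CO3, acetone, reflux
Reagents that add atoms: methyl iodide, CI (two CH3 groups)
Why: Williamson O-methylation of both phenols.

**Step 2**
Reactants: 2
Product: 3 (2,6-dimethoxybenzaldehyde)
Conditions: n-BuLi, THF, 0 °C→rt; then DMF, –78 °C→rt; H3O+
Reagents that add atoms: DMF, CN(C)C=O (adds CHO)
Why: directed ortho-metalation between the two OMe groups, then formylation.

**Step 3**
Reactants: 4 (o-cresol)
Product: 5 (2-methylanisole)
Conditions: MeI, K2CO3, acetone, reflux
Reagents that add atoms: methyl iodide, CI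
Why: Williamson O-methylation.

**Step 4**
Reactants: 5
Product: 6 (1-(4-methoxy-3-methylphenyl)ethanone)
Conditions: AcCl, AlCl3, CH2Cl2, 0 °C
Reagents that add atoms: acetyl chloride, CC(=O)Cl
Why: Friedel–Crafts acylation goes para to OMe, the strongest director, at the only open para site.

**Step 5**
Reactants: 6
Product: 7 (4-methoxy-3-methylphenol)
Conditions: mCPBA, TsOH (cat.), CH2Cl2, reflux; then K2CO3, MeOH, rt (one pot)
Reagents that add atoms: mCPBA, OOC(=O)c1cccc(Cl)c1 (supplies the aryl-O oxygen)
Why: Baeyer–Villiger oxidation with migration of the electron-rich aryl group, then acetate methanolysis.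

**Step 6**
Reactants: 7
Product: 8 (2-hydroxy-5-methoxy-4-methylbenzaldehyde)
Conditions: MgCl2, Et3N, (CH2O)n, MeCN, reflux
Reagents that add atoms: paraformaldehyde, C=O (adds CHO)
Why: Casnati–Skattebøl ortho-formylation via a magnesium phenoxide, going to the less hindered ortho site (para to Me).

**Step 7**
Reactants: 8
Product: 9 (5-methoxy-2-(methoxymethoxy)-4-methylbenzaldehyde)
Conditions: MOMCl, i-Pr2NEt, CH2Cl2, 0 °C→rt
Reagents that add atoms: chloromethyl methyl ether, COCCl
Why: MOM protection of the phenol, which also frees it from needing a later selective deprotection.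

**Step 8**
Reactants: 9
Product: 10 (2-(hydroxymethyl)-3-methoxy-4-methyl-6-(methoxymethoxy)benzaldehyde, present largely as its cyclic lactol)
Conditions: LiN(Me)CH2CH2NMe2 (from Me2NCH2CH2NHMe + n-BuLi), THF, –20 °C; n-BuLi, –20→0 °C; then CH2O (gas), –78 °C; aq NH4Cl
Reagents that add atoms: formaldehyde, C=O (adds CH2OH)
Why: Comins directed ortho-lithiation of the in situ α-amino alkoxide; the only free ortho C–H is also flanked by OMe, and lithiation is followed by trapping with formaldehyde.

**Step 9**
Reactants: 10 and 2 (as 2,6-dimethoxyphenyllithium)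
Product: 11 ((2,6-dimethoxyphenyl)[6-(hydroxymethyl)-5-methoxy-2-(methoxymethoxy)-4-methylphenyl]methanol, racemic)
Conditions: 2 + n-BuLi, THF, 0 °C (2 h); add 10 at –78 °C→rt; aq NH4Cl (neutral work-up)
Reagents that add atoms: none (2 is a numbered reactant)
Why: the lactol opens to the alkoxide aldehyde and the aryllithium adds to it (organolithium addition); the new benzhydryl stereocenter is racemic and is removed in step 10.

**Step 10**
Reactants: 11
Product: 12 ((2,6-dimethoxyphenyl)[6-(hydroxymethyl)-5-methoxy-2-(methoxymethoxy)-4-methylphenyl]methanone)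
Conditions: DDQ (1.5 equiv), CH2Cl2/H2O 20:1, 0 °C→rt
Reagents that add atoms: none
Why: DDQ hydride abstraction is selective for the electron-rich diarylcarbinol C–H over the primary benzylic alcohol, giving the ketone (no stereocenter remains).

**Step 11**
Reactants: 12
Product: 13 ([6-(chloromethyl)-5-methoxy-2-(methoxymethoxy)-4-methylphenyl](2,6-dimethoxyphenyl)methanone)
Conditions: PPh3, NCS, CH2Cl2, 0 °C
Reagents that add atoms: N-chlorosuccinimide, O=C1CCC(=O)N1Cl (adds Cl)
Why: Appel-type chlorination under neutral conditions, so the MOM group survives.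

**Step 12**
Reactants: 7
Product: 14 (2-bromo-4-methoxy-5-methylphenol)
Conditions: NBS, i-Pr2NH (cat.), CH2Cl2, –78 °C→rt
Reagents that add atoms: N-bromosuccinimide, O=C1CCC(=O)N1Br (adds Br)
Why: amine-mediated ortho-selective bromination of a phenol whose para position is blocked, at the less hindered ortho site.

**Step 13**
Reactants: 14
Product: 15 (1-bromo-5-methoxy-2-(methoxymethoxy)-4-methylbenzene)
Conditions: MOMCl, i-Pr2NEt, CH2Cl2, 0 °C→rt
Reagents that add atoms: chloromethyl methyl ether, COCCl
Why: MOM protection.

**Step 14**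
Reactants: 15 and 3
Product: 16 ((2,6-dimethoxyphenyl)[5-methoxy-2-(methoxymethoxy)-4-methylphenyl]methanol, racemic)
Conditions: t-BuLi (2 equiv), THF, –78 °C, 15 min; then 3, –78 °C→rt; aq NH4Cl
Reagents that add atoms: none (3 is a numbered reactant)
Why: Br/Li exchange followed by 1,2-addition to the aldehyde; the racemic carbinol is oxidized away in step 17.

**Step 15**
Reactants: 16
Product: 17 (3-(2,6-dimethoxyphenyl)-7-methoxy-4-(methoxymethoxy)-6-methylisobenzofuran-1(3H)-one, racemic)
Conditions: s-BuLi (3 equiv), TMEDA, THF, –78→–40 °C; CO2 (excess), –78 °C→rt; aq NaH2PO4; PPTS (cat.), CH2Cl2, rt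
Reagents that add atoms: carbon dioxide, O=C=O (adds the lactone C=O)
Why: directed ortho-lithiation of the lithium alkoxide at the site between OMe and CH(OLi)Ar (cooperative directing), carboxylation, then lactonization to the phthalide.

**Step 16**
Reactants: 17
Product: 18 (6-[(2,6-dimethoxyphenyl)(hydroxy)methyl]-N,2-dimethoxy-5-(methoxymethoxy)-N,3-dimethylbenzamide, racemic)
Conditions: MeNH(OMe)·HCl, i-PrMgCl, THF, –20→0 °C
Reagents that add atoms: N,O-dimethylhydroxylamine, CNOC (as HCl salt; adds N(OMe)Me)
Why: magnesium amide opening of the lactone gives the hydroxy Weinreb amide.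

**Step 17**
Reactants: 18
Product: 19 (6-(2,6-dimethoxybenzoyl)-N,2-dimethoxy-5-(methoxymethoxy)-N,3-dimethylbenzamide)
Conditions: Dess–Martin periodinane, NaHCO3, CH2Cl2, rt
Reagents that add atoms: none
Why: oxidation of the benzhydrol to the diaryl ketone, which removes the last racemic stereocenter.

**Step 18**
Reactants: 13 and 19
Product: 20 (bis-MOM ketone, C40H44O13)
Conditions: Mg (activated), THF, 0 °C to form the benzylic Grignard from 13; add it to 19 in THF, –78→0 °C; aq NH4Cl
Reagents that add atoms: none
Why: Weinreb ketone synthesis, where the chelated tetrahedral intermediate prevents over-addition and the hindered tetra-ortho diaryl ketones are inert to the Grignard. The CH2 adjacent to the new ketone is acidic and is not deprotonated until work-up.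

**Step 19**
Reactants: 20
Product: 21 (Acredinone B)
Conditions: conc. HCl (cat.), MeOH/THF 1:1, 50 °C
Reagents that add atoms: none
Why: acid hydrolysis of both aryl MOM acetals frees the two chelated phenols, while the aryl methyl ethers and ketones survive.

## Compound list
1 | resorcinol | Oc1cccc(O)c1 | starting material
2 | 1,3-dimethoxybenzene | COc1cccc(OC)c1 | intermediate
3 | 2,6-dimethoxybenzaldehyde | COc1cccc(OC)c1C=O | intermediate
4 | o-cresol | Cc1ccccc1O | starting material
5 | 2-methylanisole | COc1ccccc1C | intermediate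
6 | 1-(4-methoxy-3-methylphenyl)ethanone | CC(=O)c1ccc(OC)c(C)c1 | intermediate
7 | 4-methoxy-3-methylphenol | COc1ccc(O)cc1C | intermediate
8 | 2-hydroxy-5-methoxy-4-methylbenzaldehyde | COc1cc(C=O)c(O)cc1C | intermediate
9 | 5-methoxy-2-(methoxymethoxy)-4-methylbenzaldehyde | COc1cc(C=O)c(OCOC)cc1C | intermediate
10 | 2-(hydroxymethyl)-3-methoxy-4-methyl-6-(methoxymethoxy)benzaldehyde (lactol tautomer) | COc1c(CO)c(C=O)c(OCOC)cc1C | intermediate
11 | (2,6-dimethoxyphenyl)[6-(hydroxymethyl)-5-methoxy-2-(methoxymethoxy)-4-methylphenyl]methanol (racemic) | COc1c(CO)c(C(O)c2c(OC)cccc2OC)c(OCOC)cc1C | intermediate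
12 | (2,6-dimethoxyphenyl)[6-(hydroxymethyl)-5-methoxy-2-(methoxymethoxy)-4-methylphenyl]methanone | COc1c(CO)c(C(=O)c2c(OC)cccc2OC)c(OCOC)cc1C | intermediate
13 | [6-(chloromethyl)-5-methoxy-2-(methoxymethoxy)-4-methylphenyl](2,6-dimethoxyphenyl)methanone | COc1c(CCl)c(C(=O)c2c(OC)cccc2OC)c(OCOC)cc1C | intermediate (coupling fragment A)
14 | 2-bromo-4-methoxy-5-methylphenol | COc1cc(Br)c(O)cc1C | intermediate
15 | 1-bromo-5-methoxy-2-(methoxymethoxy)-4-methylbenzene | COc1cc(Br)c(OCOC)cc1C | intermediate
16 | (2,6-dimethoxyphenyl)[5-methoxy-2-(methoxymethoxy)-4-methylphenyl]methanol (racemic) | COc1cc(C(O)c2c(OC)cccc2OC)c(OCOC)cc1C | intermediate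
17 | 3-(2,6-dimethoxyphenyl)-7-methoxy-4-(methoxymethoxy)-6-methylisobenzofuran-1(3H)-one (racemic) | O=C1OC(c3c(OC)cccc3OC)c2c1c(OC)c(C)cc2OCOC | intermediate
18 | 6-[(2,6-dimethoxyphenyl)(hydroxy)methyl]-N,2-dimethoxy-5-(methoxymethoxy)-N,3-dimethylbenzamide (racemic) | CON(C)C(=O)c1c(OC)c(C)cc(OCOC)c1C(O)c1c(OC)cccc1OC | intermediate
19 | 6-(2,6-dimethoxybenzoyl)-N,2-dimethoxy-5-(methoxymethoxy)-N,3-dimethylbenzamide | CON(C)C(=O)c1c(OC)c(C)cc(OCOC)c1C(=O)c1c(OC)cccc1OC | intermediate (coupling fragment B)
20 | bis-MOM ketone | COc1c(CC(=O)c2c(OC)c(C)cc(OCOC)c2C(=O)c2c(OC)cccc2OC)c(C(=O)c2c(OC)cccc2OC)c(OCOC)cc1C | intermediate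
21 | Acredinone B | COc1cccc(OC)c1C(=O)c1c(O)cc(C)c(OC)c1CC(=O)c1c(OC)c(C)cc(O)c1C(=O)c1c(OC)cccc1OC | target

## Step count
- Total steps: 19.
- Longest linear sequence: 11 (steps 3, 4, 5, 6–11, 18, 19; the ring-B arm 3, 4, 5, 12–17, 18, 19 is also 11).

## Three steps most likely to fail
1. **Step 15 (regioselective ortho-lithiation and carboxylation).** The site between OMe and the alkoxide may compete with the site between OMOM and Me. Fallback: apply the Comins ortho-lithiation of aldehyde 9 (the step 8 method) with a CO2 quench to give the 3-hydroxyphthalide, then add 2,6-dimethoxyphenyllithium (from 2) to reach 17. This fixes the regiochemistry because only one ortho C–H is available.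
2. **Step 10 (chemoselective DDQ oxidation of the diol).** Over-oxidation of the primary alcohol, or phthalan formation, may occur. Fallback: selectively silylate the primary alcohol of 11 (TBSCl, imidazole), oxidize the benzhydrol with Dess–Martin periodinane, and remove the TBS group (TBAF) to give 12.
3. **Step 18 (benzylic Grignard formation and Weinreb addition).** Wurtz dimerization of the benzylic chloride, or sluggish addition to the very hindered amide, may occur. Fallback: convert the ring-B fragment to its S-ethyl thioester (lactone opening with Me2AlSEt, then oxidation), make the benzylzinc from 13 (Zn, LiCl), and join them by a Pd-catalysed Fukuyama coupling.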